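A direct plan would take 4′-hydroxyacetophenone A1, formylate A1 ortho to the phenol and acetylate the phenol to give A2, turn the aldehyde into the trans-vinyl epoxide A3 with a chiral 2-(methoxycarbonyl)allyl sulfonium ylide, and let zerovalent palladium ionise A3 so that the aryl acetate would move to O-3 and the phenoxide would close O1–C2 to the cis-ketone A4; ketone reduction and angeloylation would follow. Its weakest steps would be the ylide epoxidation (an ester-bearing allyl ylide has little precedent, and its carbonate base would endanger the aryl acetate), the palladium-triggered opening, acetyl relay and ring closure (an untested cascade that could scramble C-2 or end in the benzofuran), and the phenol acetylation (a step without gain in complexity).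

The route rests on two readings of the dihydrofuran ring: the acetate at C-3 is the Baeyer–Villiger image of a methyl ketone, and C-2 is the doubly activated methylene carbon (allylic, α to O-1) of a 2-(methoxycarbonyl)allyl aryl ether. The C2–C3 bond is disconnected: an aryl(acetyl) rhodium carbene at C-3 inserts into a methylene C–H bond. This one step would close the heterocycle and set both ring stereocentres cis under catalyst control; oxygen insertion with retention turns acetyl into acetoxy. No epoxide, palladium relay or protecting group is needed, and the angelate is attached early, to an acyclic alcohol.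

Key step: step 6

Assumption: 1 is bought as such; Rh2(S-PTTL)4 is assigned to the (2R,3S) product by analogy with insertions of ortho-alkoxyaryl diazoacetates, and the enantiomeric catalyst Rh2(R-PTTL)4 would be used if the sense proved opposite.

**Step 1**
Reactants: 1 3′-allyl-4′-hydroxyacetophenone; 2 methyl 2-(bromomethyl)acrylate
Product: 3 methyl 2-[(4-acetyl-2-allylphenoxy)methyl]prop-2-enoate
Conditions: K2CO3, acetone, rt
Reagents that add atoms: none
Why: Williamson etherification of the phenoxide with the allylic bromide (direct and SN2′ displacement give the same ether), which brings in C-2 and the complete acrylate at their final oxidation level.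

**Step 2**
Reactants: 3 methyl 2-[(4-acetyl-2-allylphenoxy)methyl]prop-2-enoate
Product: 4 methyl 2-({2-allyl-4-[(1S)-1-hydroxyethyl]phenoxy}methyl)prop-2-enoate
Conditions: RuCl[(S,S)-TsDPEN](p-cymene) (1 mol %), HCO2H–Et3N (5:2), EtOAc, 25 °C
Reagents that add atoms: none
Why: Noyori–Ikariya asymmetric transfer hydrogenation, in which the (S,S)-catalyst should deliver hydride to the aryl methyl ketone through its outer-sphere, CH/π-organised transition state to give the (S)-carbinol under reagent control, while the allyl and acrylate double bonds cannot use this pathway and stay untouched.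

**Step 3**
Reactants: 4 methyl 2-({2-allyl-4-[(1S)-1-hydroxyethyl]phenoxy}methyl)prop-2-enoate; 5 angelic acid [(2Z)-2-methylbut-2-enoic acid]
Product: 7 (1S)-1-(3-allyl-4-{[2-(methoxycarbonyl)prop-2-en-1-yl]oxy}phenyl)ethyl (2Z)-2-methylbut-2-enoate, via mixed anhydride 6 (not isolated)
Conditions: 5, 2,4,6-trichlorobenzoyl chloride, Et3N, toluene, rt (→ 6); then 4, toluene, 70 °C, no DMAP
Reagents that add atoms: none
Why: Yamaguchi-type acylation through the hindered mixed anhydride without a nucleophilic catalyst, so that no conjugate addition–elimination can turn the angelate into the tiglate, and with retention at the carbinol carbon because its C–O bond is not broken.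

**Step 4**
Reactants: 7 (1S)-1-(3-allyl-4-{[2-(methoxycarbonyl)prop-2-en-1-yl]oxy}phenyl)ethyl (2Z)-2-methylbut-2-enoate
Product: 8 (1S)-1-[4-{[2-(methoxycarbonyl)prop-2-en-1-yl]oxy}-3-(2-oxopropyl)phenyl]ethyl (2Z)-2-methylbut-2-enoate
Conditions: PdCl2 (10 mol %), Cu(OAc)2 (20 mol %), O2 (1 atm), DMA–H2O (7:1), rt
Reagents that add atoms: water, O
Why: Tsuji–Wacker oxidation, in which Markovnikov hydroxypalladation of the only electron-rich terminal alkene and β-hydride elimination should give the methyl ketone with dioxygen as terminal oxidant; the phenol is already etherified, so no oxypalladation to a benzofuran can occur, and the two conjugated esters are too electron-poor to bind divalent palladium.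

**Step 5**
Reactants: 8 (1S)-1-[4-{[2-(methoxycarbonyl)prop-2-en-1-yl]oxy}-3-(2-oxopropyl)phenyl]ethyl (2Z)-2-methylbut-2-enoate
Product: 9 (1S)-1-[3-(1-diazo-2-oxopropyl)-4-{[2-(methoxycarbonyl)prop-2-en-1-yl]oxy}phenyl]ethyl (2Z)-2-methylbut-2-enoate
Conditions: 4-acetamidobenzenesulfonyl azide, DBU, MeCN, 0 °C; 9 used at once
Reagents that add atoms: 4-acetamidobenzenesulfonyl azide, CC(=O)Nc1ccc(cc1)S(=O)(=O)N=[N+]=[N-]
Why: Regitz diazo transfer to the benzylic CH2, the only position acidic enough for DBU because it is activated by both the ketone and the arene; immediate use of the diazoketone keeps slow dipolar cycloaddition to the acrylate from intervening.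

**Step 6**
Reactants: 9 (1S)-1-[3-(1-diazo-2-oxopropyl)-4-{[2-(methoxycarbonyl)prop-2-en-1-yl]oxy}phenyl]ethyl (2Z)-2-methylbut-2-enoate
Product: 10 methyl 2-[(2R,3S)-3-acetyl-5-{(1S)-1-[(2Z)-2-methylbut-2-enoyloxy]ethyl}-2,3-dihydro-1-benzofuran-2-yl]prop-2-enoate (2,3-cis)
Conditions: Rh2(S-PTTL)4 [dirhodium tetrakis(N-phthaloyl-(S)-tert-leucinate)] (1 mol %), toluene, −40 → 0 °C, slow addition of 9
Reagents that add atoms: none
Why: The catalyst should extrude N2 from 9 to give an electrophilic aryl(acetyl) rhodium carbene whose carbene carbon lies five atoms from the O–CH2 hydrogens, and a concerted, asynchronous, hydride-transfer-like three-centre insertion into one of these C–H bonds forms the C2–C3 bond. The closest known reaction type is the enantioselective intramolecular 1,5-C–H insertion of ortho-alkoxyaryl diazoacetates under chiral divalent rhodium carboxylates, which gives cis-2-substituted 2,3-dihydrobenzofuran-3-carboxylates. The dihydrofuran ring (O1–C2–C3–C3a–C7a) is closed by this 1,5-insertion through a six-centre transition state, the mode that is entropically favoured over all others open to the carbene. C-2 is set by the catalyst's choice between the two diastereotopic hydrogens of the OCH2 group and C-3 by the carbene face that the phthalimido wall leaves open, and the cis relationship is the kinetic outcome because the alkenyl substituent of the reacting carbon points away from the ligand wall and so ends syn to the acetyl group; the (S)-catalyst is expected to give (2R,3S), the arrangement that becomes (2S,3S) in the target. The step needs insertion to win over cyclopropanation and ylide formation, which the substrate secures because the C–H bond is activated twice (α to O-1 and allylic), the only alkene in reach is an electron-poor 1,1-disubstituted acrylate that is a poor partner for the electrophilic carbene, and an oxonium ylide at O-1 would require a four-membered ring. The remote (1S) centre and the angelate lie outside the catalyst pocket and should not interfere.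

**Step 7**
Reactants: 10 methyl 2-[(2R,3S)-3-acetyl-5-{(1S)-1-[(2Z)-2-methylbut-2-enoyloxy]ethyl}-2,3-dihydro-1-benzofuran-2-yl]prop-2-enoate
Product: 11 methyl 2-[(2S,3S)-3-acetoxy-5-{(1S)-1-[(2Z)-2-methylbut-2-enoyloxy]ethyl}-2,3-dihydro-1-benzofuran-2-yl]prop-2-enoate (CNP0168827.1)
Conditions: mCPBA, NaHCO3, CH2Cl2, 0 °C → rt
Reagents that add atoms: 3-chloroperoxybenzoic acid, O=C(OO)c1cccc(Cl)c1
Why: Baeyer–Villiger oxidation, in which the Criegee adduct should rearrange by migration of the secondary benzylic C-3 (far better than methyl) with retention, so the cis acetyl group becomes the cis acetate (C-2 changes from R to S only because the priorities change), while the electron-poor acrylate and angelate double bonds are not expected to react with the buffered peracid.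

**Compound list**
1 | 3′-allyl-4′-hydroxyacetophenone, 1-[4-hydroxy-3-(prop-2-en-1-yl)phenyl]ethan-1-one | C=CCc1cc(C(C)=O)ccc1O | starting material
2 | methyl 2-(bromomethyl)acrylate | C=C(CBr)C(=O)OC | starting material
3 | methyl 2-[(4-acetyl-2-allylphenoxy)methyl]prop-2-enoate | C=CCc1cc(C(C)=O)ccc1OCC(=C)C(=O)OC | intermediate
4 | methyl 2-({2-allyl-4-[(1S)-1-hydroxyethyl]phenoxy}methyl)prop-2-enoate | C=CCc1cc([C@H](C)O)ccc1OCC(=C)C(=O)OC | intermediate
5 | angelic acid, (2Z)-2-methylbut-2-enoic acid | C/C=C(/C)C(=O)O | starting material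
6 | angelic 2,4,6-trichlorobenzoic anhydride | C/C=C(/C)C(=O)OC(=O)c1c(Cl)cc(Cl)cc1Cl | intermediate
7 | (1S)-1-(3-allyl-4-{[2-(methoxycarbonyl)prop-2-en-1-yl]oxy}phenyl)ethyl (2Z)-2-methylbut-2-enoate | C=CCc1cc([C@H](C)OC(=O)/C(C)=C\C)ccc1OCC(=C)C(=O)OC | intermediate
8 | (1S)-1-[4-{[2-(methoxycarbonyl)prop-2-en-1-yl]oxy}-3-(2-oxopropyl)phenyl]ethyl (2Z)-2-methylbut-2-enoate | CC(=O)Cc1cc([C@H](C)OC(=O)/C(C)=C\C)ccc1OCC(=C)C(=O)OC | intermediate
9 | (1S)-1-[3-(1-diazo-2-oxopropyl)-4-{[2-(methoxycarbonyl)prop-2-en-1-yl]oxy}phenyl]ethyl (2Z)-2-methylbut-2-enoate | CC(=O)C(=[N+]=[N-])c1cc([C@H](C)OC(=O)/C(C)=C\C)ccc1OCC(=C)C(=O)OC | intermediate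
10 | methyl 2-[(2R,3S)-3-acetyl-5-{(1S)-1-[(2Z)-2-methylbut-2-enoyloxy]ethyl}-2,3-dihydro-1-benzofuran-2-yl]prop-2-enoate (2,3-cis) | C=C(C(=O)OC)[C@@H]1Oc2ccc([C@H](C)OC(=O)/C(C)=C\C)cc2[C@@H]1C(C)=O | intermediate
11 | methyl 2-[(2S,3S)-3-acetoxy-5-{(1S)-1-[(2Z)-2-methylbut-2-enoyloxy]ethyl}-2,3-dihydro-1-benzofuran-2-yl]prop-2-enoate | C=C(C(=O)OC)[C@@H]1Oc2ccc([C@H](C)OC(=O)/C(C)=C\C)cc2[C@@H]1OC(C)=O | target

Total step count: 7. Longest linear sequence: 7 steps (1 → 11).

**Steps most likely to fail**

1. Step 6 (carbene C–H insertion). The process at risk is loss of the kinetic cis relationship: part of the insertion may run through the trans transition state, and the C-3 hydrogen of 10 (benzylic, α to the ketone) may epimerise on the catalyst or on silica. The fallback sets out from 9 and returns at 10. The insertion would be judged on C-2 alone, and the crude product would then hold the trans epimer of 10 F1. It would be deprotonated at C-3 (LiN(SiMe3)2, THF, −78 → −40 °C; the ring C2–O1 bond lies in the nodal plane of the enolate, so the phenoxide cannot be expelled) and reprotonated at −78 °C with 2,6-di-tert-butylphenol. Kinetic protonation anti to the C-2 substituent should place the acetyl group cis and give 10.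

2. Step 7 (Baeyer–Villiger oxidation). The process at risk is slow migration of the crowded cis C-3 carbon, during which the peracid may epoxidise the angelate double bond and the acid may ionise the new benzylic acetate toward the benzofuran. The fallback sets out from 4 and returns at 11, with the esterification moved behind the oxidation. 4 would be silylated (TBSCl, imidazole, DMF) to the tert-butyldimethylsilyl ether of 4 F2. This would be taken through the conditions of steps 4 to 7: Wacker oxidation to the arylacetone F3, diazo transfer to the diazoketone F4, rhodium-carbene insertion to the cis-acetyl dihydrobenzofuran F5 and Baeyer–Villiger oxidation, with no angelate present, to the cis-acetate silyl ether F6. HF·pyridine (THF, 0 °C) would free the carbinol acetate F7, which would be acylated with mixed anhydride 6 as in step 3 to give 11.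

3. Step 3 (angeloylation). The process at risk is Z-to-E isomerisation of the angeloyl unit to the tiglate during activation and heating, together with ionisation of the electron-rich benzylic alcohol and partial loss of configuration. The fallback sets out from 4 and returns at 7, with the Z double bond made after the ester bond. 4 would be acylated at 0 °C (DCC, cat. DMAP, CH2Cl2) with 2-[bis(2,2,2-trifluoroethoxy)phosphoryl]propanoic acid to the phosphonate ester F8. A Still–Gennari olefination (KN(SiMe3)2, 18-crown-6, THF, −78 °C; then acetaldehyde) should give 7 with the Z geometry under kinetic control.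

**Further compounds**
F1 | step 6 | methyl 2-[(2R,3R)-3-acetyl-5-{(1S)-1-[(2Z)-2-methylbut-2-enoyloxy]ethyl}-2,3-dihydro-1-benzofuran-2-yl]prop-2-enoate (2,3-trans) | C=C(C(=O)OC)[C@@H]1Oc2ccc([C@H](C)OC(=O)/C(C)=C\C)cc2[C@H]1C(C)=O
F2 | step 7 | methyl 2-{[2-allyl-4-[(1S)-1-{[tert-butyl(dimethyl)silyl]oxy}ethyl]phenoxy]methyl}prop-2-enoate | C=CCc1cc([C@H](C)O[Si](C)(C)C(C)(C)C)ccc1OCC(=C)C(=O)OC
F3 | step 7 | methyl 2-{[4-[(1S)-1-{[tert-butyl(dimethyl)silyl]oxy}ethyl]-2-(2-oxopropyl)phenoxy]methyl}prop-2-enoate | CC(=O)Cc1cc([C@H](C)O[Si](C)(C)C(C)(C)C)ccc1OCC(=C)C(=O)OC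
F4 | step 7 | methyl 2-{[4-[(1S)-1-{[tert-butyl(dimethyl)silyl]oxy}ethyl]-2-(1-diazo-2-oxopropyl)phenoxy]methyl}prop-2-enoate | CC(=O)C(=[N+]=[N-])c1cc([C@H](C)O[Si](C)(C)C(C)(C)C)ccc1OCC(=C)C(=O)OC
F5 | step 7 | methyl 2-[(2R,3S)-3-acetyl-5-[(1S)-1-{[tert-butyl(dimethyl)silyl]oxy}ethyl]-2,3-dihydro-1-benzofuran-2-yl]prop-2-enoate | C=C(C(=O)OC)[C@@H]1Oc2ccc([C@H](C)O[Si](C)(C)C(C)(C)C)cc2[C@@H]1C(C)=O
F6 | step 7 | methyl 2-[(2S,3S)-3-acetoxy-5-[(1S)-1-{[tert-butyl(dimethyl)silyl]oxy}ethyl]-2,3-dihydro-1-benzofuran-2-yl]prop-2-enoate | C=C(C(=O)OC)[C@@H]1Oc2ccc([C@H](C)O[Si](C)(C)C(C)(C)C)cc2[C@@H]1OC(C)=O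
F7 | step 7 | methyl 2-[(2S,3S)-3-acetoxy-5-[(1S)-1-hydroxyethyl]-2,3-dihydro-1-benzofuran-2-yl]prop-2-enoate | C=C(C(=O)OC)[C@@H]1Oc2ccc([C@H](C)O)cc2[C@@H]1OC(C)=O
F8 | step 3 | (1S)-1-(3-allyl-4-{[2-(methoxycarbonyl)prop-2-en-1-yl]oxy}phenyl)ethyl 2-[bis(2,2,2-trifluoroethoxy)phosphoryl]propanoate (both epimers at the phosphorus-bearing carbon) | C=CCc1cc([C@H](C)OC(=O)C(C)P(=O)(OCC(F)(F)F)OCC(F)(F)F)ccc1OCC(=C)C(=O)OC
A1 | direct plan | 4′-hydroxyacetophenone | CC(=O)c1ccc(O)cc1
A2 | direct plan | 4-acetyl-2-formylphenyl acetate | CC(=O)Oc1ccc(C(C)=O)cc1C=O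
A3 | direct plan | methyl 2-[(2S,3S)-3-(2-acetoxy-5-acetylphenyl)oxiran-2-yl]prop-2-enoate (trans-epoxide) | C=C(C(=O)OC)[C@@H]1O[C@H]1c1cc(C(C)=O)ccc1OC(C)=O
A4 | direct plan | methyl 2-[(2S,3S)-3-acetoxy-5-acetyl-2,3-dihydro-1-benzofuran-2-yl]prop-2-enoate (2,3-cis) | C=C(C(=O)OC)[C@@H]1Oc2ccc(C(C)=O)cc2[C@@H]1OC(C)=O
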